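**Plan**
- Retrosynthetic cuts: the C15 silyl ether; the C5=C10 alkene, traced back to a Δ1-3-ketone by an alkene shift; ring B at C6–C7 (acyloin of two esters); ring A at C3–C4 and C5–C10 ([4+2]); the diene fragment at C1–C2 (cross-metathesis) and C8–C9 (ester-enolate Claisen), back to a symmetrical E,E-C10 diol.
- Forward order: hexa-1,5-diyne → diol → Claisen rearrangement (C9) → 1-silyloxydiene → Diels–Alder reaction (ring A, C4) → acyloin condensation (ring B) → diosphenol → acetate → enone and alkene shift → desilylation.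
- Enabling feature: in ring A the C3 carbonyl carbon and the ring-fusion carbon C10 are the ends of a four-carbon unit (C3–C2–C1–C10) that flanks the two-carbon unit C4–C5, and C4 carries a methyl next to an oxidised carbon (C19). This is the imprint of a 1-oxygenated butadiene and a 2-methyl enal.
- Stereochemistry: only C4 and C9 survive. C9 comes from a reagent-controlled Ireland–Claisen rearrangement and C4 from a catalyst-controlled Diels–Alder reaction. C3, C5, C8 and C10 are created on the way and all become trigonal later, so the two remote quaternary centres are set independently.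

Key step: step 8

Numbering (halimane type): ring A = C1, C2, C3 (ketone), C4 (C18 methyl, C19 CH2OAc), C5, C10; ring B = C5, C6 (ketone), C7 (enol OH), C8 (C17 methyl), C9 (C20 methyl, side chain C11–C16), C10. β is the face of ring A that carries C19, α the face that carries C18. The target is (4S,9S).

Assumption: the sense of induction of the two chiral controllers (steps 4 and 8) is assigned from their accepted transition-state models, and both exist in either mirror-image form. C3, C5, C8 and C10 are drawn for the expected major isomers, although their configuration does not matter.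

**Step 1**
Reactants: 1 hexa-1,5-diyne
Product: 2 (2E,6E)-3,6-dimethylocta-2,6-diene-1,8-diol
Conditions: Me3Al (5 equiv), Cp2ZrCl2 (0.4 equiv), CH2Cl2, 0 → 23 °C; then (CH2O)n, 0 → 23 °C; aq. HCl
Reagents that add atoms: trimethylaluminium C[Al](C)C; paraformaldehyde, counted as formaldehyde C=O
Why: Zirconium-catalysed carboalumination (Negishi carboalumination) adds CH3–Al syn across each terminal alkyne with methyl on the internal carbon, and the alkenylalanes are hydroxymethylated with retention, so both trisubstituted alkenes should be E.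

**Step 2**
Reactants: 2 (2E,6E)-3,6-dimethylocta-2,6-diene-1,8-diol
Product: 3 (2E,6E)-8-[(tert-butyldiphenylsilyl)oxy]-3,6-dimethylocta-2,6-dien-1-ol
Conditions: NaH (1.0 equiv), THF, 0 °C; TBDPSCl (1.0 equiv), 0 → 23 °C
Reagents that add atoms: tert-butylchlorodiphenylsilane CC(C)(C)[Si](Cl)(c1ccccc1)c1ccccc1
Why: Monosilylation of a symmetrical diol through its sparingly soluble monosodium alkoxide should give mainly the mono-ether, and recovered diol is recycled.

**Step 3**
Reactants: 3 (2E,6E)-8-[(tert-butyldiphenylsilyl)oxy]-3,6-dimethylocta-2,6-dien-1-ol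
Product: 4 (2E,6E)-8-[(tert-butyldiphenylsilyl)oxy]-3,6-dimethylocta-2,6-dien-1-yl propanoate
Conditions: EtCOCl, pyridine, DMAP (cat.), CH2Cl2, 0 °C
Reagents that add atoms: propanoyl chloride CCC(=O)Cl
Why: Routine acylation of a primary allylic alcohol installs the propanoate that will supply C7, C8 and C17.

**Step 4**
Reactants: 4 (2E,6E)-8-[(tert-butyldiphenylsilyl)oxy]-3,6-dimethylocta-2,6-dien-1-yl propanoate
Product: 6 methyl (2S,3S,6E)-8-[(tert-butyldiphenylsilyl)oxy]-3-ethenyl-2,3,6-trimethyloct-6-enoate, via Claisen acid 5 (not isolated)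
Conditions: (R,R)-N,N'-bis[3,5-bis(trifluoromethyl)phenylsulfonyl]-1,2-diphenylethane-1,2-diamine (1.2 equiv), BBr3, CH2Cl2, 23 °C, then evaporation; 4, Et3N, toluene–hexane, −78 → 4 °C; aqueous work-up; Me3SiCHN2, MeOH–toluene, 0 °C
Reagents that add atoms: (trimethylsilyl)diazomethane C[Si](C)(C)C=[N+]=[N-]
Why: Enantioselective Ireland–Claisen rearrangement of the chiral boron ketene acetal through a chair transition state (E-alkene: chain equatorial, C20 methyl axial) should create the C9 quaternary centre under reagent control together with the transient C8 centre; this type of rearrangement is precedented for E-3,3-disubstituted allyl esters, and the acid is esterified in the same operation.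

**Step 5**
Reactants: 6 methyl (2S,3S,6E)-8-[(tert-butyldiphenylsilyl)oxy]-3-ethenyl-2,3,6-trimethyloct-6-enoate; 7 4,4-diethoxybut-1-ene (but-3-enal diethyl acetal)
Product: 8 methyl (2S,3S,6E)-8-[(tert-butyldiphenylsilyl)oxy]-3-[(1E)-4,4-diethoxybut-1-en-1-yl]-2,3,6-trimethyloct-6-enoate
Conditions: second-generation Hoveyda–Grubbs catalyst [RuCl2(H2IMes)(=CH-C6H4-2-OiPr)] (10 mol %), 7 (5 equiv), toluene, 70 °C
Reagents that add atoms: none
Why: Olefin cross-metathesis between the non-dimerising vinyl group on the quaternary carbon and an excess of an unhindered terminal alkene should give the E-alkene, while the trisubstituted side-chain alkene stays inert.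

**Step 6**
Reactants: 8 methyl (2S,3S,6E)-8-[(tert-butyldiphenylsilyl)oxy]-3-[(1E)-4,4-diethoxybut-1-en-1-yl]-2,3,6-trimethyloct-6-enoate
Product: 9 methyl (2S,3S,6E)-8-[(tert-butyldiphenylsilyl)oxy]-2,3,6-trimethyl-3-[(1E)-4-oxobut-1-en-1-yl]oct-6-enoate
Conditions: PPTS, acetone–H2O, 50 °C
Reagents that add atoms: water O
Why: Mild acetal hydrolysis frees the C3 aldehyde; partial migration of the alkene into conjugation would not matter, because both aldehydes give the same dienol ether.

**Step 7**
Reactants: 9 methyl (2S,3S,6E)-8-[(tert-butyldiphenylsilyl)oxy]-2,3,6-trimethyl-3-[(1E)-4-oxobut-1-en-1-yl]oct-6-enoate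
Product: 10 methyl (2S,3S,6E)-3-[(1E,3E)-4-[(tert-butyldimethylsilyl)oxy]buta-1,3-dien-1-yl]-8-[(tert-butyldiphenylsilyl)oxy]-2,3,6-trimethyloct-6-enoate
Conditions: TBSOTf, Et3N, CH2Cl2, −78 → 0 °C
Reagents that add atoms: tert-butyldimethylsilyl trifluoromethanesulfonate CC(C)(C)[Si](C)(C)OS(=O)(=O)C(F)(F)F
Why: Soft enolisation (silyl dienol ether formation) removes the doubly activated C2–H and should give the conjugated (1E,3E)-1-silyloxydiene; the hindered ester is not enolised under these conditions.

**Step 8**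
Reactants: 10 methyl (2S,3S,6E)-3-[(1E,3E)-4-[(tert-butyldimethylsilyl)oxy]buta-1,3-dien-1-yl]-8-[(tert-butyldiphenylsilyl)oxy]-2,3,6-trimethyloct-6-enoate; 11 ethyl (2E)-3-methyl-4-oxobut-2-enoate
Product: 12 Diels–Alder adduct: ring-A cyclohex-1-ene with 3β-OTBS, 4β-CHO, 4α-CH3, 5α-CO2Et and, at C10 (β), the (8S,9S) unit of 10 [C9 with C20 methyl, the silyloxyalkenyl chain and C8H(CH3)CO2Me]
Conditions: (R)-3,3-diphenyl-1-(2-methylphenyl)tetrahydro-1H,3H-pyrrolo[1,2-c][1,3,2]oxazaborole (20 mol %) activated with HNTf2 (18 mol %), CH2Cl2, −78 → −40 °C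
Reagents that add atoms: none
Why: Diels–Alder reaction: the protonated oxazaborolidine binds the formyl oxygen of 11, and the 1-silyloxydiene adds in a concerted, asynchronous [4+2] cycloaddition in which the nucleophilic diene terminus C10 bonds to C5 (β to the bound aldehyde) and the oxygen-bearing terminus C3 bonds to C4. The closest known reaction type is the cationic oxazaborolidine-catalysed cycloaddition of 2-substituted enals with 1-silyloxy-1,3-dienes. Ring A is closed in a six-membered suprafacial [4π+2π] mode; ring B is not formed here. C4 is set by the catalyst, which covers one face of the s-trans enal with a phenyl group so that the diene should add to the Si face of C4 (priorities CHO > C5 > CH3) independently of the remote C9; C5 follows from the E-alkene of 11, and C3 and C10 from the E,E-diene in the formyl-endo arrangement. The step needs regioselectivity, secured by the Lewis-acid-bound formyl group outweighing the ester, and facial selectivity at C4, secured by the catalyst; the trisubstituted side-chain alkene does not compete. Endo/exo selectivity need not be high, because C3, C5 and C10 all become trigonal in step 14.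

**Step 9**
Reactants: 12 Diels–Alder adduct
Product: 13 primary alcohol: 12 with 4β-CH2OH (C19) in place of CHO
Conditions: NaBH4, EtOH–THF, −20 → 0 °C
Reagents that add atoms: none
Why: Chemoselective borohydride reduction of the aldehyde in the presence of two esters fixes C19 at the alcohol level.

**Step 10**
Reactants: 13 primary alcohol
Product: 15 trans-fused bicyclic enediol bis(trimethylsilyl) ether: ring B closed with C6(OTMS)=C7(OTMS), (8S,9S), 5β-H, 10α-H, C19–OTMS, 3β-OTBS, C1=C2, via trimethylsilyl ether 14 (not isolated)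
Conditions: TMSCl, Et3N, toluene, 23 °C, filtration; then Na dispersion (4.4 equiv), TMSCl (5 equiv), toluene, 110 °C
Reagents that add atoms: chlorotrimethylsilane C[Si](C)(C)Cl
Why: Acyloin condensation under Rühlmann conditions couples the only two ester carbons (C6 and C7) into a six-membered ring, and trapping by TMSCl suppresses Dieckmann pathways; silyl ethers and isolated alkenes should be inert to sodium in toluene.

**Step 11**
Reactants: 15 enediol bis(trimethylsilyl) ether
Product: 17 diosphenol: 7-hydroxy-Δ7-6-ketone with 19-OH, 3β-OTBS, C1=C2, 5β-H, 10α-H, (9S), 15-OTBDPS, via acyloin 16 (not isolated)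
Conditions: Cu(OAc)2·H2O (2.2 equiv), AcOH–MeOH–H2O, 23 → 50 °C, argon
Reagents that add atoms: none
Why: Solvolysis of the three trimethylsilyl ethers gives the acyloin, which two equivalents of divalent copper acetate oxidise to the 1,2-diketone (classical acyloin oxidation); enolisation towards C8 gives the diosphenol and erases C8.

**Step 12**
Reactants: 17 diosphenol
Product: 18 19-acetate of 17
Conditions: AcCl (1.2 equiv), 2,4,6-collidine, CH2Cl2, −40 → 0 °C
Reagents that add atoms: acetyl chloride CC(=O)Cl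
Why: Acetylation with a weak base should select the primary alcohol over the hydrogen-bonded, non-ionised diosphenol hydroxyl.

**Step 13**
Reactants: 18 19-acetate
Product: 19 3β-alcohol: 18 without the tert-butyldimethylsilyl group
Conditions: 48 % aq. HF, MeCN, 0 °C
Reagents that add atoms: none
Why: Acidic fluoride cleaves the secondary TBS ether much faster than the primary TBDPS ether and leaves the acetate intact.

**Step 14**
Reactants: 19 3β-alcohol
Product: 21 15-O-tert-butyldiphenylsilyl ether of the target, via enone 20 (not isolated)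
Conditions: MnO2 (20 equiv), CH2Cl2, 23 °C, filtration; then DBU (3 equiv), toluene, 60 °C
Reagents that add atoms: none
Why: Allylic oxidation gives the Δ1-3-ketone; base-mediated alkene isomerisation then deprotonates C10 (the only enolisable site of this enone, since C4 is quaternary), protonates C2 and reconjugates through the C6 enolate to the tetrasubstituted, cross-conjugated C5=C10 enone, which removes C5 and C10 as stereocentres.

**Step 15**
Reactants: 21 15-O-tert-butyldiphenylsilyl ether of the target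
Product: 22 (4S,9S)-19-acetoxy-7,15-dihydroxyhalima-5(10),7,13E-triene-3,6-dione (CNP0512382.1)
Conditions: HF·pyridine, pyridine, THF, 0 → 23 °C
Reagents that add atoms: none
Why: Buffered fluoride desilylation frees the allylic alcohol without touching the acetate, the diosphenol or the dienone.

**Compound list**
1 | hexa-1,5-diyne | C#CCCC#C | starting material
2 | (2E,6E)-3,6-dimethylocta-2,6-diene-1,8-diol | OC/C=C(C)/CC/C(C)=C/CO | intermediate
3 | (2E,6E)-8-[(tert-butyldiphenylsilyl)oxy]-3,6-dimethylocta-2,6-dien-1-ol | OC/C=C(C)/CC/C(C)=C/CO[Si](c1ccccc1)(c1ccccc1)C(C)(C)C | intermediate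
4 | (2E,6E)-8-[(tert-butyldiphenylsilyl)oxy]-3,6-dimethylocta-2,6-dien-1-yl propanoate | CCC(=O)OC/C=C(C)/CC/C(C)=C/CO[Si](c1ccccc1)(c1ccccc1)C(C)(C)C | intermediate
5 | (2S,3S,6E)-8-[(tert-butyldiphenylsilyl)oxy]-3-ethenyl-2,3,6-trimethyloct-6-enoic acid | C=C[C@](C)(CC/C(C)=C/CO[Si](c1ccccc1)(c1ccccc1)C(C)(C)C)[C@H](C)C(=O)O | intermediate
6 | methyl (2S,3S,6E)-8-[(tert-butyldiphenylsilyl)oxy]-3-ethenyl-2,3,6-trimethyloct-6-enoate | C=C[C@](C)(CC/C(C)=C/CO[Si](c1ccccc1)(c1ccccc1)C(C)(C)C)[C@H](C)C(=O)OC | intermediate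
7 | 4,4-diethoxybut-1-ene | C=CCC(OCC)OCC | starting material
8 | methyl (2S,3S,6E)-8-[(tert-butyldiphenylsilyl)oxy]-3-[(1E)-4,4-diethoxybut-1-en-1-yl]-2,3,6-trimethyloct-6-enoate | CCOC(OCC)C/C=C/[C@](C)(CC/C(C)=C/CO[Si](c1ccccc1)(c1ccccc1)C(C)(C)C)[C@H](C)C(=O)OC | intermediate
9 | methyl (2S,3S,6E)-8-[(tert-butyldiphenylsilyl)oxy]-2,3,6-trimethyl-3-[(1E)-4-oxobut-1-en-1-yl]oct-6-enoate | O=CC/C=C/[C@](C)(CC/C(C)=C/CO[Si](c1ccccc1)(c1ccccc1)C(C)(C)C)[C@H](C)C(=O)OC | intermediate
10 | methyl (2S,3S,6E)-3-[(1E,3E)-4-[(tert-butyldimethylsilyl)oxy]buta-1,3-dien-1-yl]-8-[(tert-butyldiphenylsilyl)oxy]-2,3,6-trimethyloct-6-enoate | CC(C)(C)[Si](C)(C)O/C=C/C=C/[C@](C)(CC/C(C)=C/CO[Si](c1ccccc1)(c1ccccc1)C(C)(C)C)[C@H](C)C(=O)OC | intermediate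
11 | ethyl (2E)-3-methyl-4-oxobut-2-enoate | CCOC(=O)/C=C(\C)C=O | starting material
12 | Diels–Alder adduct (3β-OTBS, 4β-CHO, 4α-CH3, 5α-CO2Et, 10β-C9 unit, C1=C2) | O=C[C@]1(C)[C@@H](C(=O)OCC)[C@H]([C@](C)(CC/C(C)=C/CO[Si](c2ccccc2)(c2ccccc2)C(C)(C)C)[C@H](C)C(=O)OC)C=C[C@@H]1O[Si](C)(C)C(C)(C)C | intermediate
13 | primary alcohol (12 with C19 as CH2OH) | OC[C@]1(C)[C@@H](C(=O)OCC)[C@H]([C@](C)(CC/C(C)=C/CO[Si](c2ccccc2)(c2ccccc2)C(C)(C)C)[C@H](C)C(=O)OC)C=C[C@@H]1O[Si](C)(C)C(C)(C)C | intermediate
14 | C19 trimethylsilyl ether of 13 | C[Si](C)(C)OC[C@]1(C)[C@@H](C(=O)OCC)[C@H]([C@](C)(CC/C(C)=C/CO[Si](c2ccccc2)(c2ccccc2)C(C)(C)C)[C@H](C)C(=O)OC)C=C[C@@H]1O[Si](C)(C)C(C)(C)C | intermediate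
15 | bicyclic enediol bis(trimethylsilyl) ether (C6(OTMS)=C7(OTMS), C19–OTMS, 3β-OTBS, trans ring fusion) | C[Si](C)(C)OC[C@]1(C)[C@H]2C(O[Si](C)(C)C)=C(O[Si](C)(C)C)[C@@H](C)[C@@](C)(CC/C(C)=C/CO[Si](c3ccccc3)(c3ccccc3)C(C)(C)C)[C@@H]2C=C[C@@H]1O[Si](C)(C)C(C)(C)C | intermediate
16 | acyloin (6-oxo-7-hydroxy form, C7 epimers, 19-OH free) | OC[C@]1(C)[C@H]2C(=O)C(O)[C@@H](C)[C@@](C)(CC/C(C)=C/CO[Si](c3ccccc3)(c3ccccc3)C(C)(C)C)[C@@H]2C=C[C@@H]1O[Si](C)(C)C(C)(C)C | intermediate
17 | diosphenol (7-hydroxy-Δ7-6-ketone, 19-OH, 3β-OTBS, C1=C2) | OC[C@]1(C)[C@H]2C(=O)C(O)=C(C)[C@@](C)(CC/C(C)=C/CO[Si](c3ccccc3)(c3ccccc3)C(C)(C)C)[C@@H]2C=C[C@@H]1O[Si](C)(C)C(C)(C)C | intermediate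
18 | 19-acetate of 17 | CC(=O)OC[C@]1(C)[C@H]2C(=O)C(O)=C(C)[C@@](C)(CC/C(C)=C/CO[Si](c3ccccc3)(c3ccccc3)C(C)(C)C)[C@@H]2C=C[C@@H]1O[Si](C)(C)C(C)(C)C | intermediate
19 | 3β-alcohol (18 without TBS) | CC(=O)OC[C@]1(C)[C@H]2C(=O)C(O)=C(C)[C@@](C)(CC/C(C)=C/CO[Si](c3ccccc3)(c3ccccc3)C(C)(C)C)[C@@H]2C=C[C@@H]1O | intermediate
20 | Δ1-3-ketone (enone) | CC(=O)OC[C@]1(C)[C@H]2C(=O)C(O)=C(C)[C@@](C)(CC/C(C)=C/CO[Si](c3ccccc3)(c3ccccc3)C(C)(C)C)[C@@H]2C=CC1=O | intermediate
21 | 15-O-tert-butyldiphenylsilyl ether of the target | CC(=O)OC[C@@]1(C)C(=O)CCC2=C1C(=O)C(O)=C(C)[C@@]2(C)CC/C(C)=C/CO[Si](c3ccccc3)(c3ccccc3)C(C)(C)C | intermediate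
22 | (4S,9S)-19-acetoxy-7,15-dihydroxyhalima-5(10),7,13E-triene-3,6-dione (CNP0512382.1) | CC(=O)OC[C@@]1(C)C(=O)CCC2=C1C(=O)C(O)=C(C)[C@@]2(C)CC/C(C)=C/CO | target

**Totals**
Total step count: 15. Longest linear sequence: 15 steps (from 1; compounds 7 and 11 are purchased).

**Steps most likely to fail**

1. Step 8. Bond formation at the diene terminus C10, which sits next to a quaternary carbon, may be slow. The acidic catalyst may protodesilylate the dienol ether or divert it into an open-chain Mukaiyama–Michael addition, and facial control at C4 may be incomplete. The fallback sets out from 10 and 11: the cycloaddition is promoted by an achiral Lewis acid (Me2AlCl, CH2Cl2, −78 °C), which keeps the aldehyde-directed regiochemistry. Because C9 is already fixed, the adduct formed on the other dienophile face, the ring-A antipodal cycloadduct F1, is a diastereomer of 12 and is removed by chromatography, here or after step 9. The route is rejoined at 12.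

2. Step 14. The alkene shift may stop at an equilibrium that retains the Δ1-3-ketone, or C5 may be deprotonated too slowly once the diosphenol is ionised. The fallback sets out from 19: MnO2 oxidation with isolation of enone 20, then conjugate reduction of the unhindered enone with [(Ph3P)CuH]6 (toluene, 23 °C) to the saturated 3-ketone F2. Dehydrogenation through the C6 enol with DDQ (dioxane, 80 °C) introduces the C5=C10 alkene and returns to 21.

3. Step 5. The vinyl group on the quaternary carbon may be too hindered for productive metathesis, so that the partner alkene only dimerises. The fallback sets out from 6: hydroboration with 9-BBN (THF), then NaBO3·4H2O, gives the primary alcohol F3. Dess–Martin periodinane gives the aldehyde F4, and Ph3P=CHCHO (toluene, 80 °C) gives the E-enal F5. γ-Deprotonation and O-silylation under the conditions of step 7 return to 10.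

**Further compounds**
F1 | step 8 | ring-A antipodal cycloadduct (C3, C4, C5 and C10 inverted relative to 12) | O=C[C@@]1(C)[C@H](C(=O)OCC)[C@@H]([C@](C)(CC/C(C)=C/CO[Si](c2ccccc2)(c2ccccc2)C(C)(C)C)[C@H](C)C(=O)OC)C=C[C@H]1O[Si](C)(C)C(C)(C)C
F2 | step 14 | saturated 3-ketone (20 with C1–C2 reduced) | CC(=O)OC[C@]1(C)[C@H]2C(=O)C(O)=C(C)[C@@](C)(CC/C(C)=C/CO[Si](c3ccccc3)(c3ccccc3)C(C)(C)C)[C@@H]2CCC1=O
F3 | step 5 | primary alcohol (6 with the vinyl group as CH2CH2OH) | OCC[C@](C)(CC/C(C)=C/CO[Si](c1ccccc1)(c1ccccc1)C(C)(C)C)[C@H](C)C(=O)OC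
F4 | step 5 | aldehyde (6 with the vinyl group as CH2CHO) | O=CC[C@](C)(CC/C(C)=C/CO[Si](c1ccccc1)(c1ccccc1)C(C)(C)C)[C@H](C)C(=O)OC
F5 | step 5 | E-enal (conjugated isomer of 9) | O=C/C=C/C[C@](C)(CC/C(C)=C/CO[Si](c1ccccc1)(c1ccccc1)C(C)(C)C)[C@H](C)C(=O)OC
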